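The target is read as a carbocyclic octalin into which nitrogen has been inserted. Undoing the bonds N4–C5 and N4–C9a turns the azepine (N4, C5–C9, C9a) back into a cyclohexane (C5–C9, C9a) fused to ring B. In the last step the C3 azide opens a C1–C9a epoxide at C9a, C5 migrates from C9a to nitrogen and N2 leaves. This one operation closes the pyrrolidine, enlarges the six-membered carbocycle to the seven-membered azacycle and frees the C1 carbinol. Since C1 carries no hydrogen, the iminium can only become the C9=C9a enamine. The precursor is a tricyclic lactone epoxide without ring nitrogen that carries an azido lactone side chain.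

Key step: step 15

Assumption: Stemona numbering is kept for all intermediates (N4; pyrrolidine C1–C3, C9a; azepine C5–C9; ring B C9, C10, C11, C12, C1, C9a; ethyl C16–C17; fused lactone C13–C15; side-chain lactone C18–C22; β = the face of ring B that carries the ethyl group, O–C11 and C13). C9 becomes sp2 in step 15 and is drawn 9R, the epimer expected on equilibration of ketone 17; its epimer would converge on the same target.

Step 1
Reactants: 1 (4S)-3-(tert-butoxycarbonyl)-2,2-dimethyl-1,3-oxazolidine-4-carboxylic acid (N-Boc-L-serine acetonide)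
Product: 2 S-ethyl (4S)-3-(tert-butoxycarbonyl)-2,2-dimethyl-1,3-oxazolidine-4-carbothioate
Conditions: EtSH, DCC, DMAP (cat.), CH2Cl2, 0 °C to rt
Reagents that add atoms: ethanethiol, CCS
Why: Steglich-type thioesterification of the urethane-protected acid keeps the bought serine centre (C3) intact and provides the acyl partner for a Fukuyama coupling.

Step 2
Reactants: 2 S-ethyl thioester; 3 methyl (2R)-3-bromo-2-methylpropanoate
Product: 5 tert-butyl (4S)-4-[(3S)-4-methoxy-3-methyl-4-oxobutanoyl]-2,2-dimethyl-1,3-oxazolidine-3-carboxylate, via zinc homoenolate 4 (not isolated)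
Conditions: 3, Zn dust, I2 (5 mol %), DMA, 70 °C; then 2, PdCl2(PPh3)2 (5 mol %), toluene, rt
Reagents that add atoms: none
Why: Fukuyama coupling, in which zinc insertion gives a configurationally stable ester-bearing alkylzinc (C20 is bought with 3) and the Pd-catalysed acyl substitution of the thioester stops at the ketone without racemising C3.

Step 3
Reactants: 5 γ-keto ester
Product: 7 tert-butyl (4S)-2,2-dimethyl-4-[(2S,4S)-4-methyl-5-oxooxolan-2-yl]-1,3-oxazolidine-3-carboxylate, via hydroxy ester 6 (not isolated)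
Conditions: L-Selectride, THF, −78 °C to rt; then H2O
Reagents that add atoms: none
Why: Felkin–Anh reduction, in which the bulky hydride attacks the ketone anti to the oxazolidine nitrogen and sets C18 syn to the C3–N bond, after which the alkoxide closes the γ-lactone by displacing methoxide.

Step 4
Reactants: 7 oxazolidine lactone
Product: 8 tert-butyl N-[(1S)-2-hydroxy-1-[(2S,4S)-4-methyl-5-oxooxolan-2-yl]ethyl]carbamate
Conditions: AcOH–H2O (4:1), 40 °C
Reagents that add atoms: none
Why: Mild acid hydrolysis cleaves the N,O-acetonide, which is far more labile than the Boc group or the γ-lactone, and touches no stereocentre.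

Step 5
Reactants: 8 N-Boc amino alcohol
Product: 9 tert-butyl N-[(1R)-2-iodo-1-[(2S,4S)-4-methyl-5-oxooxolan-2-yl]ethyl]carbamate
Conditions: I2, PPh3, imidazole, CH2Cl2, 0 °C
Reagents that add atoms: iodine, II
Why: Appel iodination of the primary alcohol (SN2 at C2) works as for iodoalanine derivatives, and the changed descriptor at C3 reflects only the new CIP priorities.

Step 6
Reactants: 10 4-(cyclohex-1-en-1-yl)morpholine; 11 propanal
Product: 13 (2E)-2-propylidenecyclohexan-1-one, via dienamine 12 (not isolated)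
Conditions: toluene, reflux (Dean–Stark); then aq AcOH, rt
Reagents that add atoms: none
Why: Stork enamine aldol condensation avoids self-condensation of the aldehyde, and hydrolysis of the dienamine gives the thermodynamically preferred E-alkylidene ketone.

Step 7
Reactants: 14 3-methylfuran-2(5H)-one
Product: 15 tert-butyl(dimethyl)[(3-methylfuran-2-yl)oxy]silane
Conditions: TBSOTf, Et3N, CH2Cl2, 0 °C
Reagents that add atoms: tert-butyldimethylsilyl triflate, CC(C)(C)[Si](C)(C)OS(=O)(=O)C(F)(F)F
Why: Soft enolisation and O-silylation of the butenolide are driven by formation of the aromatic 2-silyloxyfuran.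

Step 8
Reactants: 13 (2E)-2-propylidenecyclohexan-1-one; 15 silyloxyfuran
Product: 17 (5R)-3-methyl-5-{(1R)-1-[(1R)-2-oxocyclohexyl]propyl}furan-2(5H)-one, via silyl enol ether 16 (not isolated)
Conditions: Sc(OTf)3 / chiral N,N′-dioxide ligand (10 mol %), CH2Cl2, −20 °C; then dilute aq HCl–THF
Reagents that add atoms: none
Why: Catalytic asymmetric vinylogous Mukaiyama–Michael addition, in which the Sc(III) complex binds the enone carbonyl and shields one face of C10, the furan attacks through its C5 in an open transition state that places the ethyl group and the ring oxygen anti (setting C10 and C11 together), and protonation of 16 leaves the equilibrating, later erased C9 centre.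

Step 9
Reactants: 17 keto butenolide
Product: 18 (5R)-5-{(1R)-1-[(1R)-2-(dibromomethylidene)cyclohexyl]propyl}-3-methylfuran-2(5H)-one
Conditions: CBr4, PPh3, toluene, 0 to 80 °C
Reagents that add atoms: carbon tetrabromide, BrC(Br)(Br)Br
Why: Ramirez dibromoolefination (Wittig reaction of Ph3P=CBr2) turns the ketone carbon C9a into an alkylidene carbon and brings in C1 with two handles, the weakly basic ylide sparing the butenolide.

Step 10
Reactants: 18 gem-dibromoalkene
Product: 19 (3aR,8aR,9R,9aR)-4-bromo-9-ethyl-3-methylidene-3a,5,6,7,8,8a,9,9a-octahydronaphtho[2,3-b]furan-2(3H)-one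
Conditions: Pd(PtBu3)2 (10 mol %), Cy2NMe, toluene, 90 °C
Reagents that add atoms: none
Why: Intramolecular Heck reaction, in which oxidative addition into either C–Br bond is reversible with the bulky PtBu3 ligand, only the palladium syn to C9 can add 6-exo-trig to C12 on the butenolide face that carries C10 (cis fusion, sets C12), and syn β-hydride elimination is possible only towards the methyl group, which gives the exocyclic methylene and keeps the second bromide.

Step 11
Reactants: 19 bromo α-methylene lactone
Product: 20 (3S,3aR,8aR,9R,9aR)-4-bromo-9-ethyl-3-methyl-3a,5,6,7,8,8a,9,9a-octahydronaphtho[2,3-b]furan-2(3H)-one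
Conditions: H2 (1 atm), RhCl(PPh3)3 (5 mol %), toluene–EtOH, rt
Reagents that add atoms: none
Why: Homogeneous hydrogenation reduces only the 1,1-disubstituted alkene, leaves the tetrasubstituted bromoalkene alone and delivers hydrogen to the convex face of the cis-fused lactone (the face of H-11 and H-12), which sets C13 with its methyl group on the concave side.

Step 12
Reactants: 9 iodide; 20 alkenyl bromide
Product: 22 octalin lactone carbamate with the chain CH2–CH(NHBoc)–lactone at C1 and the alkene C1=C9a (3S,9R,10R,11R,12S,13S,18S,20S), via alkylzinc iodide 21 (not isolated)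
Conditions: 9, Zn dust, I2 (cat.), DMF, rt; then 20, Pd2(dba)3 (2.5 mol %), SPhos (10 mol %), 50 °C
Reagents that add atoms: none
Why: Negishi coupling, since β-carbamato alkylzinc iodides of the iodoalanine type resist β-elimination in DMF and couple with hindered alkenyl bromides under Pd/SPhos catalysis, forming C1–C2 without touching a stereocentre.

Step 13
Reactants: 22 carbamate
Product: 25 azide with N3 in place of NHBoc at C3 (3S,9R,10R,11R,12S,13S,18S,20S), via silyl carbamate 23 (not isolated), via primary amine 24 (not isolated)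
Conditions: TMSOTf, 2,6-lutidine, CH2Cl2, 0 °C; MeOH; then imidazole-1-sulfonyl azide·HCl, NaHCO3, CuSO4 (cat.), MeOH–H2O, rt
Reagents that add atoms: imidazole-1-sulfonyl azide hydrochloride, [N-]=[N+]=NS(=O)(=O)n1ccnc1.Cl
Why: Silyl triflate cleavage of the Boc group avoids protic acid at the tetrasubstituted alkene, and the Cu-catalysed diazo transfer converts NH2 into N3 with retention at C3 under conditions too weakly basic to epimerise C13.

Step 14
Reactants: 25 azido alkene
Product: 26 C1–C9a α-epoxide of 25 (1S,3S,9R,9aR,10R,11R,12R,13S,18S,20S)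
Conditions: DMDO, acetone–CH2Cl2, −20 °C
Reagents that add atoms: dimethyldioxirane, CC1(C)OO1
Why: Epoxidation of the electron-rich tetrasubstituted alkene by neutral DMDO takes place from the α face, opposite the axial C11–O bond and the fused lactone, which sets C1 (and the transient C9a) and spares azide and lactones.

Step 15
Reactants: 26 azido epoxide
Product: 29 target CNP0179500.1 (1S,3S,10R,11R,12R,13S,18S,20S), via aminodiazonium ion 27 (not isolated), via iminium alkoxide 28 (not isolated)
Conditions: Sc(OTf)3 (10 mol %), HFIP–CH2Cl2, −40 °C to rt; aq NaHCO3 wash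
Reagents that add atoms: none
Why: The Lewis acid in HFIP activates the epoxide, which opens at C9a (the carbon remote from the electron-withdrawing lactone and azide) as the inner azide nitrogen attacks from the β face anti to the C9a–O bond to give 27, then C5 shifts from C9a to nitrogen while N2 leaves, and 28 passes its C9 proton to the alkoxide to give 29. The closest known reaction type is the intramolecular Schmidt reaction of alkyl azides with tertiary carbocations generated from epoxides or alkenes. The pyrrolidine (N4, C3, C2, C1, C9a) closes by a 5-endo epoxide opening, tolerated because C9a–O cleavage at the fully substituted carbon is far advanced, while the azepine is not closed but arises by one-atom enlargement of the cyclohexane C5–C9, C9a. No new stereocentre is formed: C1 keeps the C–O bond set in step 14, C3 is untouched, and C9 and C9a become sp2. Of the three groups on C9a only C5 can migrate without strain, because a shift of C9 would place an E-configured C=N+ in a seven-membered ring and a shift of C1 would give an azetidine, and proton loss can only go to C9 because C1 bears no hydrogen. Release of epoxide strain and loss of N2 make the cascade irreversible, and under acid the product is stored as its α-hydroxy iminium ion, in which the C1 carbinol cannot ionise.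

Compound list
1 | (4S)-3-(tert-butoxycarbonyl)-2,2-dimethyl-1,3-oxazolidine-4-carboxylic acid | CC1(C)OC[C@@H](C(=O)O)N1C(=O)OC(C)(C)C | starting material
2 | S-ethyl (4S)-3-(tert-butoxycarbonyl)-2,2-dimethyl-1,3-oxazolidine-4-carbothioate | CC1(C)OC[C@@H](C(=O)SCC)N1C(=O)OC(C)(C)C | intermediate
3 | methyl (2R)-3-bromo-2-methylpropanoate | BrC[C@H](C)C(=O)OC | starting material
4 | [(2R)-3-methoxy-2-methyl-3-oxopropyl]zinc bromide | Br[Zn]C[C@H](C)C(=O)OC | intermediate
5 | tert-butyl (4S)-4-[(3S)-4-methoxy-3-methyl-4-oxobutanoyl]-2,2-dimethyl-1,3-oxazolidine-3-carboxylate | CC1(C)OC[C@@H](C(=O)C[C@H](C)C(=O)OC)N1C(=O)OC(C)(C)C | intermediate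
6 | tert-butyl (4S)-4-[(1S,3S)-1-hydroxy-4-methoxy-3-methyl-4-oxobutyl]-2,2-dimethyl-1,3-oxazolidine-3-carboxylate | CC1(C)OC[C@@H]([C@@H](O)C[C@H](C)C(=O)OC)N1C(=O)OC(C)(C)C | intermediate
7 | tert-butyl (4S)-2,2-dimethyl-4-[(2S,4S)-4-methyl-5-oxooxolan-2-yl]-1,3-oxazolidine-3-carboxylate | CC1(C)OC[C@@H]([C@@H]2C[C@H](C)C(=O)O2)N1C(=O)OC(C)(C)C | intermediate
8 | tert-butyl N-[(1S)-2-hydroxy-1-[(2S,4S)-4-methyl-5-oxooxolan-2-yl]ethyl]carbamate | OC[C@H](NC(=O)OC(C)(C)C)[C@@H]1C[C@H](C)C(=O)O1 | intermediate
9 | tert-butyl N-[(1R)-2-iodo-1-[(2S,4S)-4-methyl-5-oxooxolan-2-yl]ethyl]carbamate | IC[C@H](NC(=O)OC(C)(C)C)[C@@H]1C[C@H](C)C(=O)O1 | intermediate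
10 | 4-(cyclohex-1-en-1-yl)morpholine | C1CCC(=CC1)N1CCOCC1 | starting material
11 | propanal | CCC=O | starting material
12 | 4-[(6E)-6-propylidenecyclohex-1-en-1-yl]morpholine | CC/C=C1\CCCC=C1N1CCOCC1 | intermediate
13 | (2E)-2-propylidenecyclohexan-1-one | CC/C=C1\CCCCC1=O | intermediate
14 | 3-methylfuran-2(5H)-one | CC1=CCOC1=O | starting material
15 | tert-butyl(dimethyl)[(3-methylfuran-2-yl)oxy]silane | Cc1ccoc1O[Si](C)(C)C(C)(C)C | intermediate
16 | (5S)-5-[(1R)-1-(2-{[tert-butyl(dimethyl)silyl]oxy}cyclohex-1-en-1-yl)propyl]-3-methylfuran-2(5H)-one | CC[C@H](C1=C(O[Si](C)(C)C(C)(C)C)CCCC1)[C@@H]1C=C(C)C(=O)O1 | intermediate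
17 | (5R)-3-methyl-5-{(1R)-1-[(1R)-2-oxocyclohexyl]propyl}furan-2(5H)-one | CC[C@H]([C@H]1CCCCC1=O)[C@@H]1C=C(C)C(=O)O1 | intermediate
18 | (5R)-5-{(1R)-1-[(1R)-2-(dibromomethylidene)cyclohexyl]propyl}-3-methylfuran-2(5H)-one | CC[C@H]([C@H]1CCCCC1=C(Br)Br)[C@@H]1C=C(C)C(=O)O1 | intermediate
19 | (3aR,8aR,9R,9aR)-4-bromo-9-ethyl-3-methylidene-3a,5,6,7,8,8a,9,9a-octahydronaphtho[2,3-b]furan-2(3H)-one | CC[C@@H]1[C@H]2CCCCC2=C(Br)[C@H]2[C@@H]1OC(=O)C2=C | intermediate
20 | (3S,3aR,8aR,9R,9aR)-4-bromo-9-ethyl-3-methyl-3a,5,6,7,8,8a,9,9a-octahydronaphtho[2,3-b]furan-2(3H)-one | CC[C@@H]1[C@H]2CCCCC2=C(Br)[C@H]2[C@@H]1OC(=O)[C@H]2C | intermediate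
21 | {(2R)-2-[(tert-butoxycarbonyl)amino]-2-[(2S,4S)-4-methyl-5-oxooxolan-2-yl]ethyl}zinc iodide | I[Zn]C[C@H](NC(=O)OC(C)(C)C)[C@@H]1C[C@H](C)C(=O)O1 | intermediate
22 | octalin lactone carbamate, C1=C9a alkene, NHBoc at C3 (3S,9R,10R,11R,12S,13S,18S,20S) | CC[C@@H]1[C@H]2CCCCC2=C(C[C@H](NC(=O)OC(C)(C)C)[C@@H]2C[C@H](C)C(=O)O2)[C@H]2[C@@H]1OC(=O)[C@H]2C | intermediate
23 | trimethylsilyl carbamate of amine 24 | CC[C@@H]1[C@H]2CCCCC2=C(C[C@H](NC(=O)O[Si](C)(C)C)[C@@H]2C[C@H](C)C(=O)O2)[C@H]2[C@@H]1OC(=O)[C@H]2C | intermediate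
24 | primary amine, NH2 at C3 (3S,9R,10R,11R,12S,13S,18S,20S) | CC[C@@H]1[C@H]2CCCCC2=C(C[C@H](N)[C@@H]2C[C@H](C)C(=O)O2)[C@H]2[C@@H]1OC(=O)[C@H]2C | intermediate
25 | azide, N3 at C3, C1=C9a alkene (3S,9R,10R,11R,12S,13S,18S,20S) | CC[C@@H]1[C@H]2CCCCC2=C(C[C@H](N=[N+]=[N-])[C@@H]2C[C@H](C)C(=O)O2)[C@H]2[C@@H]1OC(=O)[C@H]2C | intermediate
26 | azido C1–C9a α-epoxide (1S,3S,9R,9aR,10R,11R,12R,13S,18S,20S) | CC[C@@H]1[C@H]2CCCC[C@@]23O[C@@]3(C[C@H](N=[N+]=[N-])[C@@H]2C[C@H](C)C(=O)O2)[C@H]2[C@@H]1OC(=O)[C@H]2C | intermediate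
27 | aminodiazonium alkoxide, N4 bound to the β face of C9a, drawn as zwitterion | CC[C@@H]1[C@H]2CCCC[C@]23N([N+]#N)[C@H]([C@@H]4C[C@H](C)C(=O)O4)C[C@]3([O-])[C@H]2[C@@H]1OC(=O)[C@H]2C | intermediate
28 | ring-expanded iminium alkoxide, N4=C9a, drawn as zwitterion | CC[C@@H]1[C@H]2CCCC[N+]3=C2[C@]([O-])(C[C@H]3[C@@H]2C[C@H](C)C(=O)O2)[C@H]2[C@@H]1OC(=O)[C@H]2C | intermediate
29 | CNP0179500.1 (1S,3S,10R,11R,12R,13S,18S,20S) | CC[C@@H]1C2=C3N(CCCC2)[C@H]([C@@H]2C[C@H](C)C(=O)O2)C[C@]3(O)[C@H]2[C@@H]1OC(=O)[C@H]2C | target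

Total step count: 15. Longest linear sequence: 9 steps (1 → 2 → 5 → 7 → 8 → 9 → 22 → 25 → 26 → 29). The branches from 10/11 and from 14 are equally long.

Steps most likely to fail

Step 15. After ionisation at C9a, a 1,2-shift from C1 (semipinacol) or loss of a proton may outrun the 5-endo capture by the weakly nucleophilic azide. The fallback separates C–N bond formation from the migration. It sets out from 26 and returns at 29.
- Staudinger reduction (PMe3, wet THF) should give amino epoxide F1.
- The amine is a far better nucleophile than the azide. It opens the epoxide at C9a under mild, non-ionising Lewis acid catalysis (LiClO4 or Yb(OTf)3, MeCN, heat) to give the fused pyrrolidine amino alcohol F2.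
- NCS converts F2 into N-chloroamine F3.
- AgBF4 abstracts chloride and triggers the Stieglitz-type shift of C5 from C9a to nitrogen, and Et3N releases 29 from the iminium salt.

Step 8. The α-branched exocyclic enone may give poor facial or simple diastereoselectivity, and its double bond may drift into the ring. The fallback builds C9–C10 by enamine catalysis and C11 by catalyst-controlled allylation. It sets out from propanal 11 and returns at 17.
- Henry reaction with nitromethane and dehydration (MsCl, Et3N) give (E)-1-nitrobut-1-ene F4.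
- Michael addition of cyclohexanone under a D-proline-derived pyrrolidine–thiourea catalyst gives the syn nitro ketone F5.
- A Nef reaction (NaOMe; H2SO4–MeOH; aqueous acid) gives keto aldehyde F6.
- Iridium-catalysed 2-(alkoxycarbonyl)allylation (methyl 2-{[(tert-butoxycarbonyl)oxy]methyl}acrylate, cyclometalated Ir–SEGPHOS complex, iPrOH), followed by lactonisation, gives α-methylene lactone F7.
- RhCl3-catalysed migration of the exocyclic double bond into the ring gives 17.

Step 10. Palladium may stay at the C–Br bond that cannot cyclise, or a palladium hydride may re-add and move the exocyclic alkene into conjugation with C1=C9a. The fallback replaces the two-electron process by a radical one. It sets out from 18 and returns at 20. Slow addition of Bu3SnH (one equivalent) with AIBN in refluxing benzene removes one bromine, the α-bromovinyl radical inverts and cyclises 6-exo onto C12, and the lactone radical takes hydrogen on the convex face. This skips 19 and step 11.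

Further compounds
F1 | step 15 | amino epoxide (NH2 at C3, C1–C9a α-epoxide) | CC[C@@H]1[C@H]2CCCC[C@@]23O[C@@]3(C[C@H](N)[C@@H]2C[C@H](C)C(=O)O2)[C@H]2[C@@H]1OC(=O)[C@H]2C
F2 | step 15 | fused pyrrolidine amino alcohol (N4–C9a bond on the β face, C1–OH α) | CC[C@@H]1[C@H]2CCCC[C@]23N[C@H]([C@@H]4C[C@H](C)C(=O)O4)C[C@]3(O)[C@H]2[C@@H]1OC(=O)[C@H]2C
F3 | step 15 | N-chloroamine of F2 | CC[C@@H]1[C@H]2CCCC[C@]23N(Cl)[C@H]([C@@H]4C[C@H](C)C(=O)O4)C[C@]3(O)[C@H]2[C@@H]1OC(=O)[C@H]2C
F4 | step 8 | (E)-1-nitrobut-1-ene | CC/C=C/[N+](=O)[O-]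
F5 | step 8 | (2R)-2-[(2R)-1-nitrobutan-2-yl]cyclohexan-1-one | CC[C@H]([C@H]1CCCCC1=O)C[N+](=O)[O-]
F6 | step 8 | (2R)-2-[(1R)-2-oxocyclohexyl]butanal | CC[C@H]([C@H]1CCCCC1=O)C=O
F7 | step 8 | α-methylene lactone, C9, C10 and C11 configured as in 17 | CC[C@H]([C@H]1CCCCC1=O)[C@@H]1CC(=C)C(=O)O1
F0 | step 10 | none | none
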